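**Analysis of the target**

The target 22 is a 2-arylbenzofuran. A 6-hydroxybenzofuran is bonded through its C2 to C1 of a resorcinol ring (ring A, hydroxyls on C3 and C5), and ring A C2, the position wedged between the benzofuranyl group and the C3 hydroxyl, carries a ten-carbon chain. Numbered from the benzylic carbon C1' to C8', the chain is a geranyl unit that keeps the E C2'=C3' alkene but ends in an (R)-carbinol at C6' next to a C7'=C8' methylene. C6' is the only stereocentre and sits far from every other functional group, so nothing in the molecule can relay stereochemistry to it and it has to be set by a chiral reagent. The sensitive elements are the three electron-rich phenols (easily oxidized as phenoxides), the ortho-allylphenol array C3–OH/C2'=C3' (it closes to a chroman under acid), the secondary allylic alcohol (it ionizes under acid) and the nucleophilic C3 of the benzofuran. The difficulties are the regiochemistry at the crowded ring A C2, where direct electrophilic allylation of the free arylbenzofuran would not go, the remote stereocentre, and a final unmasking that must avoid acid. The strategy rests on one relationship: the C6' carbinol with its C7'=C8' methylene is the 1,3-transposed form of an E C6'=C7' alkene bearing a C8' hydroxyl. That E 2-methyl-2-en-1-ol is among the best substrates for titanium–tartrate epoxidation, and its carbon skeleton and alkene geometry are those of geranyl acetate.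

**Retrosynthetic reasoning**

22 from 21. Only the three O–Si bonds are cut. Keeping the phenols as triisopropylsilyl ethers until the last step means the end game needs fluoride only, so neither chroman formation nor ionization of the allylic alcohol can occur.

21 from 19 and 18. The isopropenyl carbinol is folded back into an oxirane across C6'–C7' with a leaving group on C8' (epoxy iodide 19, made from epoxy alcohol 18). The forward reaction is a reductive elimination by zinc that breaks C7'–O and C8'–I and leaves C6'–O untouched. This converts an epoxy alcohol, which can be made in one enantiomeric form, into the tertiary-substituted allylic alcohol, which cannot easily be made so directly.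

18 from 17 (key disconnection). The C6'–O and C7'–O bonds of the oxirane are cut to give the E allylic alcohol 17. The forward step must choose one face of the C6'=C7' alkene and ignore the C2'=C3' alkene. The C8' hydroxyl does both by binding the chiral titanium catalyst. The cut is made here and not on a smaller fragment because 17 has only this one free hydroxyl and no unprotected phenol, so the stereocentre enters late, catalytically, and travels through only three further steps.

17 from 16, and 16 from 8 and 13. After removal of a silyl group from the C8' oxygen, the C1'–C2 (ring A) bond is cut. This gives two fragments of similar size, the aryl bromide 8 and the allylic bromide 13. The bromine of 8 marks ring A C2, so the regiochemistry of the union is set before the coupling. The forward reaction is a halogen–lithium exchange, transmetalation to copper (14, 15) and SN2 allylation, which must keep the E C2'=C3' geometry.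

13 from 12, 11, 10 and 9. The chain is geranyl acetate 9 with its two ends differentiated. The C8–O bond comes from an E-selective allylic oxidation of the terminal methyl group (10). Silylation (11), removal of the acetate (12) and bromination (13) exchange the roles of the two oxygens. Both trisubstituted alkenes are inherited with the correct geometry.

8 from 7 and 6. This is a protecting-group exchange. The methyl ethers of 6 are robust enough for the construction of the heterocycle, but their cleavage needs a strong Lewis acid, so it is placed before any alkene or stereocentre exists. Silylation of triphenol 7 then gives 8.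

6 from 3 and 4 (through 5). The furan ring is cut at the C3–C3a bond and the O1–C2 bond, giving the aryl alkyne 3 and the iodophenol 4. Forward, a Sonogashira coupling joins the two carbons and the phenol oxygen adds across the alkyne of 5. The aryl iodide reacts in preference to the hindered aryl bromide, which is kept for the later coupling.

3 from 2 and 1. The alkyne comes from aldehyde 2 by one-carbon homologation. The bromine of 2 comes from electrophilic bromination of the symmetrical aldehyde 1, which occurs ortho to the formyl group and para to a methoxy group, at the carbon that becomes ring A C2.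

**Alternatives that were turned down**

Alternative 1: Ring A is built around the chain by a Danheiser benzannulation. The disconnection cuts ring A bonds C3–C4, C5–C6 and C2–C3, leading to the cyclobutenone A2 (benzofuranyl on C3, the complete silyl-protected chain on C4) and the silyloxyalkyne A3. Heating the two should give phenol A1 by 4π ring opening, [2+2] cycloaddition with A3, a second 4π opening, 6π electrocyclization and tautomerization.
- For: the substitution pattern of ring A is fixed by the mechanism, no organometallic is needed at the crowded C2, the conditions are neutral, and the two ring A oxygens emerge differentiated. On regiocontrol of ring A this plan is at least as strong as the chosen one, which depends on a bromine marker and on an aryl-metal ortho to a silyl ether.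
- Against: A2 must already carry the whole chain with its stereocentre on an sp3 ring carbon, so the asymmetric step is still needed and comes earlier. A2 itself needs a ketene cycloaddition and a regioselective alkylation, a long linear sequence. After ring opening of A2 the ketene terminus lies near the allylic C1' hydrogens and the C2'=C3' alkene, so hydrogen shift and intramolecular cycloaddition can compete with the bimolecular step. The allylic silyl ether and the stereocentre would also pass through prolonged heating.
- Comparison: the chosen route keeps the benzene ring and the terpene chain as bought and places the stereocentre last under catalyst control, in fewer steps.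

Alternative 2: The E trisubstituted alkene is made while the fragments are joined. The C3'–methyl and C1'–C2' bonds are cut, leading to the (R)-enynol A5 and the ring A benzylic chloride A6. Zirconium-catalysed syn methylalumination of the alkyne of A5, followed by palladium-catalysed coupling of the new alkenyl–aluminium bond with A6, should give A4, which is identical with compound 21 of the chosen route.
- For: it is the most convergent plan. The alkene geometry comes from a highly stereoselective syn addition, and only the desilylation remains after the union. On convergence and on the number of steps after fragment coupling it is stronger than the chosen route.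
- Against: A5 needs its own asymmetric synthesis on a small volatile molecule. Its free hydroxyl becomes an aluminium alkoxide three carbons from the alkyne, and its 1,1-disubstituted alkene is a possible second site for carbometalation. A6 is a doubly ortho-substituted, very electron-rich benzylic chloride that ionizes easily. Making it still requires metalation of ring A C2, followed by formylation, reduction and chlorination.
- Comparison: the carboalumination solves a geometry problem that the chosen route does not have, since geranyl acetate supplies the E alkene. In exchange the chosen route offers a stereocentre set catalytically on an advanced intermediate by a reaction whose sense of induction is predictable.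

Alternative 3: The furan is closed last by an intramolecular Wittig reaction. The C2=C3 bond of the furan is cut, leading to the phosphonium salt A8, in which the ring A acid carrying the complete protected chain is esterified with the phenol of the benzylphosphonium unit. A tertiary amine in hot toluene should deprotonate the benzylic carbon, and olefination of the ester carbonyl should give A7.
- For: this closure is a classical and dependable way to 2-arylbenzofurans, needs no transition metal and is unambiguous in regiochemistry. As a furan synthesis it is as reliable as the Sonogashira cyclization used in the chosen route.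
- Against: the key step is spent on the easiest part of the target. The chain attachment at ring A C2 and the C6' stereocentre remain unsolved and must be dealt with before A8 is assembled. The valuable chain then has to survive acid chloride formation, acylation, and heating with amine hydrobromide. Phosphonium salt formation with acid is incompatible with silyl ethers, which restricts the order of steps and adds protecting-group operations.
- Comparison: the chosen route forms the furan early from simple materials and keeps the risk in the step that creates the stereocentre.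

Key step: step 12

Remarks: Ar stands for 2-[6-(triisopropylsilyloxy)-1-benzofuran-2-yl]-4,6-bis(triisopropylsilyloxy)phenyl. Primed locants refer to the chain (C1' benzylic to C8'). Compounds 1, 4 and 9 are taken to be catalogue compounds.

**Route**

Step 1
Reactants: 1 3,5-dimethoxybenzaldehyde
Product: 2 2-bromo-3,5-dimethoxybenzaldehyde
Conditions: NBS, MeCN, 0 °C to rt
Reagents that add atoms: N-bromosuccinimide, O=C1CCC(=O)N1Br
Why: Electrophilic aromatic bromination; C2 (equivalent to C6) is para to one methoxy group and ortho to the other and is less shielded than C4 between the two methoxy groups, so the halogen should enter at the future chain-bearing carbon of ring A.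

Step 2
Reactants: 2 2-bromo-3,5-dimethoxybenzaldehyde
Product: 3 2-bromo-1-ethynyl-3,5-dimethoxybenzene
Conditions: dimethyl (1-diazo-2-oxopropyl)phosphonate, K2CO3, MeOH, rt
Reagents that add atoms: dimethyl (1-diazo-2-oxopropyl)phosphonate (Ohira–Bestmann reagent), COP(=O)(OC)C(=[N+]=[N-])C(C)=O
Why: Ohira–Bestmann (Seyferth–Gilbert) homologation; methanolysis of the reagent frees the diazomethylphosphonate anion, which adds to the aldehyde, eliminates phosphate and loses N2 with a 1,2-shift to give the terminal alkyne. The aryl bromide and the methyl ethers are inert to carbonate in methanol.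

Step 3
Reactants: 3 2-bromo-1-ethynyl-3,5-dimethoxybenzene, 4 2-iodo-5-methoxyphenol
Product: 6 2-(2-bromo-3,5-dimethoxyphenyl)-6-methoxy-1-benzofuran, via alkynylphenol 5 (not isolated)
Conditions: PdCl2(PPh3)2 (cat.), CuI (cat.), Et3N, DMF, rt then 60 °C
Reagents that add atoms: none
Why: Sonogashira coupling followed by 5-endo-dig heteroannulation of the ortho-alkynylphenol; zerovalent palladium inserts into the C–I bond much faster than into the hindered, electron-rich C–Br bond, and the phenol oxygen then adds across the metal-activated alkyne to close the furan with the methoxy group at C6.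

Step 4
Reactants: 6 2-(2-bromo-3,5-dimethoxyphenyl)-6-methoxy-1-benzofuran
Product: 7 4-bromo-5-(6-hydroxy-1-benzofuran-2-yl)benzene-1,3-diol
Conditions: BBr3 (excess), CH2Cl2, −78 °C to rt; then H2O
Reagents that add atoms: none
Why: Lewis-acid cleavage of aryl methyl ethers; boron binds each ether oxygen and bromide removes the methyl group by SN2. The aryl bromide and the benzofuran tolerate these conditions, and the step is placed before any alkene or stereocentre is present.

Step 5
Reactants: 7 4-bromo-5-(6-hydroxy-1-benzofuran-2-yl)benzene-1,3-diol
Product: 8 2-[2-bromo-3,5-bis(triisopropylsilyloxy)phenyl]-6-(triisopropylsilyloxy)-1-benzofuran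
Conditions: TIPSCl, imidazole, DMF, rt to 40 °C
Reagents that add atoms: triisopropylsilyl chloride, CC(C)[Si](Cl)(C(C)C)C(C)C
Why: Imidazole-promoted silylation of phenols; the bulky silyl ethers should survive organolithium and organocopper chemistry at low temperature, mild acid, the titanium peroxide system and zinc, and can be removed at the end with fluoride instead of acid.

Step 6
Reactants: 9 geranyl acetate
Product: 10 (2E,6E)-8-hydroxy-3,7-dimethylocta-2,6-dien-1-yl acetate
Conditions: SeO2 (cat.), t-BuOOH, salicylic acid (cat.), CH2Cl2, rt
Reagents that add atoms: selenium dioxide, O=[Se]=O (oxygen carrier, catalytic); tert-butyl hydroperoxide, CC(C)(C)OO (terminal source of the oxygen)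
Why: Selenium dioxide allylic oxidation (ene reaction, then [2,3]-sigmatropic shift); the terminal alkene is more electron-rich than the alkene next to the acetate, and the mechanism hydroxylates the methyl group trans to the chain, giving the E allylic alcohol.

Step 7
Reactants: 10 (2E,6E)-8-hydroxy-3,7-dimethylocta-2,6-dien-1-yl acetate
Product: 11 (2E,6E)-8-(tert-butyldimethylsilyloxy)-3,7-dimethylocta-2,6-dien-1-yl acetate
Conditions: TBSCl, imidazole, CH2Cl2, 0 °C to rt
Reagents that add atoms: tert-butyldimethylsilyl chloride, CC(C)(C)[Si](C)(C)Cl
Why: Standard silylation of a primary alcohol; the alkyl silyl ether withstands acetate methanolysis, bromination and the arylcopper, and is later cleaved by mild acid that leaves aryl triisopropylsilyl ethers intact.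

Step 8
Reactants: 11 (2E,6E)-8-(tert-butyldimethylsilyloxy)-3,7-dimethylocta-2,6-dien-1-yl acetate
Product: 12 (2E,6E)-8-(tert-butyldimethylsilyloxy)-3,7-dimethylocta-2,6-dien-1-ol
Conditions: K2CO3 (cat.), MeOH, rt
Reagents that add atoms: none
Why: Base-catalysed transesterification of the acetate with methanol; a primary alkyl silyl ether is stable to carbonate in methanol.

Step 9
Reactants: 12 (2E,6E)-8-(tert-butyldimethylsilyloxy)-3,7-dimethylocta-2,6-dien-1-ol
Product: 13 [(2E,6E)-8-bromo-2,6-dimethylocta-2,6-dien-1-yl]oxy(tert-butyl)dimethylsilane
Conditions: CBr4, PPh3, CH2Cl2, 0 °C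
Reagents that add atoms: carbon tetrabromide, BrC(Br)(Br)Br
Why: Appel reaction; bromide displaces the alkoxyphosphonium group at the primary allylic carbon under neutral conditions, so the alkene geometry and the silyl ether should be preserved. The bromide is used without storage.

Step 10
Reactants: 8 2-[2-bromo-3,5-bis(triisopropylsilyloxy)phenyl]-6-(triisopropylsilyloxy)-1-benzofuran, 13 [(2E,6E)-8-bromo-2,6-dimethylocta-2,6-dien-1-yl]oxy(tert-butyl)dimethylsilane
Product: 16 tert-butyldimethylsilyl ether of (2E,6E)-8-Ar-2,6-dimethylocta-2,6-dien-1-ol, via aryllithium 14 (not isolated), via arylcopper 15 (not isolated)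
Conditions: t-BuLi (2.1 equiv), Et2O, −78 °C; CuBr·SMe2, −78 to −40 °C; then 13, THF, −78 to 0 °C
Reagents that add atoms: none
Why: Bromine–lithium exchange, transmetalation to copper and copper-mediated SN2 allylation; the second equivalent of t-BuLi destroys the tert-butyl bromide formed in the exchange. The arylcopper should attack the unhindered primary carbon of 13, because attack at the fully substituted γ-carbon would create a quaternary centre next to a hindered arene. The C1'–C2 bond therefore forms at the carbon marked by bromine with the E C2'=C3' alkene intact.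

Step 11
Reactants: 16 tert-butyldimethylsilyl ether of (2E,6E)-8-Ar-2,6-dimethylocta-2,6-dien-1-ol
Product: 17 (2E,6E)-8-Ar-2,6-dimethylocta-2,6-dien-1-ol
Conditions: CSA (cat.), MeOH/CH2Cl2, 0 °C
Reagents that add atoms: none
Why: Acid-catalysed methanolysis of a primary alkyl silyl ether; aryl triisopropylsilyl ethers are much more resistant to acid, and no free phenol is present that could add to the alkenes.

Step 12
Reactants: 17 (2E,6E)-8-Ar-2,6-dimethylocta-2,6-dien-1-ol
Product: 18 [(2R,3R)-3-[(3E)-5-Ar-3-methylpent-3-en-1-yl]-2-methyloxiran-2-yl]methanol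
Conditions: Ti(OiPr)4 (cat.), D-(−)-DET (cat.), t-BuOOH, 4 Å MS, CH2Cl2, −20 °C
Reagents that add atoms: tert-butyl hydroperoxide, CC(C)(C)OO
Why: This is a Sharpless asymmetric epoxidation of an E 2-methyl-2-alken-1-ol, the closest known reaction type and a favoured substrate class. The C8' alkoxide and the tert-butyl peroxide replace isopropoxide ligands on the dimeric tartrate complex of tetravalent titanium, and the peroxide oxygen activated by coordination is transferred to the C6'=C7' alkene in a concerted, stereospecific syn addition. The oxirane is therefore closed by a bimolecular oxygen-atom transfer that forms C6'–O and C7'–O together ([2+1] mode), not by cyclization of a preformed chain. Both new stereocentres are set by the reagent: the D-(−)-tartrate selects the alkene face that leads to the 2R,3R epoxy alcohol (6'R,7'R), the mirror image of the 2S,3S series that the L-(+)-ester gives with E allylic alcohols. Their trans relationship follows from the E geometry of the alkene. The step needs enantiofacial selectivity and site selectivity over the C2'=C3' alkene and the benzofuran C2=C3 bond; both are secured by the C8' hydroxyl, the only group able to bind titanium, because alkenes without an allylic hydroxyl are not oxidized by this system at −20 °C. All phenols are silylated, so no internal nucleophile can open the trisubstituted epoxide, and molecular sieves keep the catalyst dry. Only C6' is carried to the target; C7' and the ring are consumed in step 14.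

Step 13
Reactants: 18 [(2R,3R)-3-[(3E)-5-Ar-3-methylpent-3-en-1-yl]-2-methyloxiran-2-yl]methanol
Product: 19 (2S,3R)-2-(iodomethyl)-2-methyl-3-[(3E)-5-Ar-3-methylpent-3-en-1-yl]oxirane
Conditions: PPh3, I2, imidazole, THF, 0 °C
Reagents that add atoms: iodine, II
Why: Garegg–Samuelsson (Appel-type) iodination; iodide displaces the alkoxyphosphonium group at C8' while imidazole takes up the acid, so the epoxide should stay closed. The spatial arrangement is unchanged; the descriptor at C7' becomes S only because iodine raises the rank of C8'.

Step 14
Reactants: 19 (2S,3R)-2-(iodomethyl)-2-methyl-3-[(3E)-5-Ar-3-methylpent-3-en-1-yl]oxirane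
Product: 21 (3R,6E)-8-Ar-2,6-dimethylocta-1,6-dien-3-ol, via alkylzinc iodide 20 (not isolated)
Conditions: Zn dust (activated), EtOH, 60 °C; aq. NH4Cl
Reagents that add atoms: none
Why: Zinc-mediated reductive β-elimination of an epoxy iodide; zinc inserts into the C8'–I bond and the organozinc expels the β-oxygen by breaking C7'–O, which gives the C7'=C8' methylene and the C6' alkoxide. The C6'–O bond is not involved, so the R configuration set in step 12 is retained.

Step 15
Reactants: 21 (3R,6E)-8-Ar-2,6-dimethylocta-1,6-dien-3-ol
Product: 22 5-(6-hydroxy-1-benzofuran-2-yl)-4-[(2E,6R)-6-hydroxy-3,7-dimethylocta-2,7-dien-1-yl]benzene-1,3-diol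
Conditions: Bu4NF, AcOH, THF, 0 °C to rt, under argon
Reagents that add atoms: none
Why: Fluoride-mediated cleavage of the three aryl silyl ethers, driven by Si–F bond formation; acetic acid buffers the phenoxides against oxidation and is far too weak to cause chroman formation or ionization of the allylic alcohol.

**Compound list**

1 | 3,5-dimethoxybenzaldehyde | COc1cc(OC)cc(C=O)c1 | starting material
2 | 2-bromo-3,5-dimethoxybenzaldehyde | COc1cc(OC)c(Br)c(C=O)c1 | intermediate
3 | 2-bromo-1-ethynyl-3,5-dimethoxybenzene | COc1cc(OC)c(Br)c(C#C)c1 | intermediate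
4 | 2-iodo-5-methoxyphenol | COc1ccc(I)c(O)c1 | starting material
5 | 2-[(2-bromo-3,5-dimethoxyphenyl)ethynyl]-5-methoxyphenol (not isolated) | COc1ccc(C#Cc2cc(OC)cc(OC)c2Br)c(O)c1 | intermediate
6 | 2-(2-bromo-3,5-dimethoxyphenyl)-6-methoxy-1-benzofuran | COc1ccc2cc(-c3cc(OC)cc(OC)c3Br)oc2c1 | intermediate
7 | 4-bromo-5-(6-hydroxy-1-benzofuran-2-yl)benzene-1,3-diol | Oc1ccc2cc(-c3cc(O)cc(O)c3Br)oc2c1 | intermediate
8 | 2-[2-bromo-3,5-bis(triisopropylsilyloxy)phenyl]-6-(triisopropylsilyloxy)-1-benzofuran | Brc1c(O[Si](C(C)C)(C(C)C)C(C)C)cc(O[Si](C(C)C)(C(C)C)C(C)C)cc1-c1cc2ccc(O[Si](C(C)C)(C(C)C)C(C)C)cc2o1 | intermediate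
9 | geranyl acetate, (2E)-3,7-dimethylocta-2,6-dien-1-yl acetate | CC(C)=CCC/C(C)=C/COC(C)=O | starting material
10 | (2E,6E)-8-hydroxy-3,7-dimethylocta-2,6-dien-1-yl acetate | OC/C(C)=C/CC/C(C)=C/COC(C)=O | intermediate
11 | (2E,6E)-8-(tert-butyldimethylsilyloxy)-3,7-dimethylocta-2,6-dien-1-yl acetate | CC(C)(C)[Si](C)(C)OC/C(C)=C/CC/C(C)=C/COC(C)=O | intermediate
12 | (2E,6E)-8-(tert-butyldimethylsilyloxy)-3,7-dimethylocta-2,6-dien-1-ol | CC(C)(C)[Si](C)(C)OC/C(C)=C/CC/C(C)=C/CO | intermediate
13 | [(2E,6E)-8-bromo-2,6-dimethylocta-2,6-dien-1-yl]oxy(tert-butyl)dimethylsilane | CC(C)(C)[Si](C)(C)OC/C(C)=C/CC/C(C)=C/CBr | intermediate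
14 | {2-[6-(triisopropylsilyloxy)-1-benzofuran-2-yl]-4,6-bis(triisopropylsilyloxy)phenyl}lithium (not isolated) | [Li]c1c(O[Si](C(C)C)(C(C)C)C(C)C)cc(O[Si](C(C)C)(C(C)C)C(C)C)cc1-c1cc2ccc(O[Si](C(C)C)(C(C)C)C(C)C)cc2o1 | intermediate
15 | {2-[6-(triisopropylsilyloxy)-1-benzofuran-2-yl]-4,6-bis(triisopropylsilyloxy)phenyl}copper (not isolated) | [Cu]c1c(O[Si](C(C)C)(C(C)C)C(C)C)cc(O[Si](C(C)C)(C(C)C)C(C)C)cc1-c1cc2ccc(O[Si](C(C)C)(C(C)C)C(C)C)cc2o1 | intermediate
16 | tert-butyl{[(2E,6E)-8-{2-[6-(triisopropylsilyloxy)-1-benzofuran-2-yl]-4,6-bis(triisopropylsilyloxy)phenyl}-2,6-dimethylocta-2,6-dien-1-yl]oxy}dimethylsilane | CC(C)(C)[Si](C)(C)OC/C(C)=C/CC/C(C)=C/Cc1c(O[Si](C(C)C)(C(C)C)C(C)C)cc(O[Si](C(C)C)(C(C)C)C(C)C)cc1-c1cc2ccc(O[Si](C(C)C)(C(C)C)C(C)C)cc2o1 | intermediate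
17 | (2E,6E)-8-{2-[6-(triisopropylsilyloxy)-1-benzofuran-2-yl]-4,6-bis(triisopropylsilyloxy)phenyl}-2,6-dimethylocta-2,6-dien-1-ol | OC/C(C)=C/CC/C(C)=C/Cc1c(O[Si](C(C)C)(C(C)C)C(C)C)cc(O[Si](C(C)C)(C(C)C)C(C)C)cc1-c1cc2ccc(O[Si](C(C)C)(C(C)C)C(C)C)cc2o1 | intermediate
18 | [(2R,3R)-3-[(3E)-5-Ar-3-methylpent-3-en-1-yl]-2-methyloxiran-2-yl]methanol, the (6'R,7'R)-6',7'-epoxy-8'-ol | OC[C@@]1(C)O[C@@H]1CC/C(C)=C/Cc1c(O[Si](C(C)C)(C(C)C)C(C)C)cc(O[Si](C(C)C)(C(C)C)C(C)C)cc1-c1cc2ccc(O[Si](C(C)C)(C(C)C)C(C)C)cc2o1 | intermediate
19 | (2S,3R)-2-(iodomethyl)-2-methyl-3-[(3E)-5-Ar-3-methylpent-3-en-1-yl]oxirane, the 8'-iodide of 18 | IC[C@@]1(C)O[C@@H]1CC/C(C)=C/Cc1c(O[Si](C(C)C)(C(C)C)C(C)C)cc(O[Si](C(C)C)(C(C)C)C(C)C)cc1-c1cc2ccc(O[Si](C(C)C)(C(C)C)C(C)C)cc2o1 | intermediate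
20 | iodo{[(2S,3R)-2-methyl-3-[(3E)-5-Ar-3-methylpent-3-en-1-yl]oxiran-2-yl]methyl}zinc (not isolated) | I[Zn]C[C@@]1(C)O[C@@H]1CC/C(C)=C/Cc1c(O[Si](C(C)C)(C(C)C)C(C)C)cc(O[Si](C(C)C)(C(C)C)C(C)C)cc1-c1cc2ccc(O[Si](C(C)C)(C(C)C)C(C)C)cc2o1 | intermediate
21 | (3R,6E)-8-{2-[6-(triisopropylsilyloxy)-1-benzofuran-2-yl]-4,6-bis(triisopropylsilyloxy)phenyl}-2,6-dimethylocta-1,6-dien-3-ol | C=C(C)[C@H](O)CC/C(C)=C/Cc1c(O[Si](C(C)C)(C(C)C)C(C)C)cc(O[Si](C(C)C)(C(C)C)C(C)C)cc1-c1cc2ccc(O[Si](C(C)C)(C(C)C)C(C)C)cc2o1 | intermediate
22 | 5-(6-hydroxy-1-benzofuran-2-yl)-4-[(2E,6R)-6-hydroxy-3,7-dimethylocta-2,7-dien-1-yl]benzene-1,3-diol | C=C(C)[C@H](O)CC/C(C)=C/Cc1c(O)cc(O)cc1-c1cc2ccc(O)cc2o1 | target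

**Step count and least certain steps**

Total: 15 steps. Longest linear sequence: 11 steps (steps 1 to 5 and 10 to 15, from 1). The chain branch from 9 (steps 6 to 9) joins at step 10.

Step 12 (key step). The most likely failure is incomplete enantiofacial control together with slow turnover. The substrate is very lipophilic and bulky, and traces of water degrade the titanium–tartrate catalyst, so some background epoxidation through less selective species could lower the enantiomeric purity of C6'. The fallback sets out from 21 of unsatisfactory enantiomeric purity and returns to 21. Oxidation of the allylic alcohol with Dess–Martin periodinane should give the isopropenyl ketone (6E)-8-Ar-2,6-dimethylocta-1,6-dien-3-one F1. Reduction of F1 with catecholborane and the (S)-2-methyl-CBS-oxazaborolidine at −78 °C should return 21. The configuration would then be set by reagent-controlled hydride delivery, with the isopropenyl group acting as the larger substituent, which is expected to give the R carbinol.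

Step 10. The most likely failure is anionic migration of the triisopropylsilyl group from O3 to the lithiated C2 (retro-Brook rearrangement) before transmetalation. Sluggish allylation by the doubly ortho-substituted arylcopper and partial attack at the γ-carbon are further risks. The fallback sets out from 8 and returns to 16 without any aryllithium. Miyaura borylation of 8 (B2pin2, Pd(dppf)Cl2, KOAc, dioxane, 90 °C) should give the aryl pinacol boronate 2-Ar-4,4,5,5-tetramethyl-1,3,2-dioxaborolane F2. Palladium-catalysed allyl–aryl Suzuki coupling of F2 with 13 (Pd2(dba)3, SPhos, K3PO4, THF/H2O, 50 °C) should proceed through a π-allyl complex of divalent palladium that couples at its less substituted terminus, giving 16.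

Step 14 (with step 13). The most likely failures are opening of the epoxide by iodide during the iodination and simple reduction of the C–I bond without elimination in the zinc step. The fallback sets out from 18 and returns to 21 by a Wharton transposition. Oxidation of 18 (SO3·pyridine, DMSO, iPr2NEt) should give the epoxy aldehyde (2S,3R)-2-methyl-3-[(3E)-5-Ar-3-methylpent-3-en-1-yl]oxirane-2-carbaldehyde F3. Hydrazine hydrate with catalytic acetic acid in methanol at 0 °C should convert F3 into the epoxy hydrazone F4 (not isolated). F4 opens the oxirane at C7' and loses nitrogen, so C8' becomes the methylene carbon and the C6'–O bond, with its configuration, is kept.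

Step 3. The most likely failure is competing insertion of palladium into the aryl bromide of 3 or 6 at the temperature needed for ring closure, leading to oligomers, together with oxidative dimerization of the alkyne. The fallback sets out from 3 and returns to 6 without palladium (Castro–Stephens benzofuran synthesis). Compound 3 is converted with CuI in aqueous ammonia and ethanol into the copper acetylide [(2-bromo-3,5-dimethoxyphenyl)ethynyl]copper F5. Heating F5 with 4 in pyridine should couple at the aryl iodide only and cyclize in the same operation to 6.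

**Further compounds**

F1 | step 12 | (6E)-8-{2-[6-(triisopropylsilyloxy)-1-benzofuran-2-yl]-4,6-bis(triisopropylsilyloxy)phenyl}-2,6-dimethylocta-1,6-dien-3-one | C=C(C)C(=O)CC/C(C)=C/Cc1c(O[Si](C(C)C)(C(C)C)C(C)C)cc(O[Si](C(C)C)(C(C)C)C(C)C)cc1-c1cc2ccc(O[Si](C(C)C)(C(C)C)C(C)C)cc2o1
F2 | step 10 | 2-{2-[6-(triisopropylsilyloxy)-1-benzofuran-2-yl]-4,6-bis(triisopropylsilyloxy)phenyl}-4,4,5,5-tetramethyl-1,3,2-dioxaborolane | CC1(C)OB(OC1(C)C)c1c(O[Si](C(C)C)(C(C)C)C(C)C)cc(O[Si](C(C)C)(C(C)C)C(C)C)cc1-c1cc2ccc(O[Si](C(C)C)(C(C)C)C(C)C)cc2o1
F3 | step 14 | (2S,3R)-2-methyl-3-[(3E)-5-Ar-3-methylpent-3-en-1-yl]oxirane-2-carbaldehyde | O=C[C@@]1(C)O[C@@H]1CC/C(C)=C/Cc1c(O[Si](C(C)C)(C(C)C)C(C)C)cc(O[Si](C(C)C)(C(C)C)C(C)C)cc1-c1cc2ccc(O[Si](C(C)C)(C(C)C)C(C)C)cc2o1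
F4 | step 14 | hydrazone of the epoxy aldehyde F3 | NN=C[C@@]1(C)O[C@@H]1CC/C(C)=C/Cc1c(O[Si](C(C)C)(C(C)C)C(C)C)cc(O[Si](C(C)C)(C(C)C)C(C)C)cc1-c1cc2ccc(O[Si](C(C)C)(C(C)C)C(C)C)cc2o1
F5 | step 3 | [(2-bromo-3,5-dimethoxyphenyl)ethynyl]copper | [Cu]C#Cc1cc(OC)cc(OC)c1Br
A1 | alternative 1 | 2-[(2E,6R)-6-(tert-butyldimethylsilyloxy)-3,7-dimethylocta-2,7-dien-1-yl]-3-[6-(triisopropylsilyloxy)-1-benzofuran-2-yl]-5-(triisopropylsilyloxy)phenol | C=C(C)[C@H](O[Si](C)(C)C(C)(C)C)CC/C(C)=C/Cc1c(O)cc(O[Si](C(C)C)(C(C)C)C(C)C)cc1-c1cc2ccc(O[Si](C(C)C)(C(C)C)C(C)C)cc2o1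
A2 | alternative 1 | 4-[(2E,6R)-6-(tert-butyldimethylsilyloxy)-3,7-dimethylocta-2,7-dien-1-yl]-3-[6-(triisopropylsilyloxy)-1-benzofuran-2-yl]cyclobut-2-en-1-one | O=C1C=C(c2cc3ccc(O[Si](C(C)C)(C(C)C)C(C)C)cc3o2)C1C/C=C(C)/CC[C@@H](O[Si](C)(C)C(C)(C)C)C(C)=C
A3 | alternative 1 | (triisopropylsilyloxy)ethyne | C#CO[Si](C(C)C)(C(C)C)C(C)C
A4 | alternative 2 | (3R,6E)-8-{2-[6-(triisopropylsilyloxy)-1-benzofuran-2-yl]-4,6-bis(triisopropylsilyloxy)phenyl}-2,6-dimethylocta-1,6-dien-3-ol (identical with 21) | C=C(C)[C@H](O)CC/C(C)=C/Cc1c(O[Si](C(C)C)(C(C)C)C(C)C)cc(O[Si](C(C)C)(C(C)C)C(C)C)cc1-c1cc2ccc(O[Si](C(C)C)(C(C)C)C(C)C)cc2o1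
A5 | alternative 2 | (3R)-2-methylhept-1-en-6-yn-3-ol | C=C(C)[C@H](O)CCC#C
A6 | alternative 2 | 2-[2-(chloromethyl)-3,5-bis(triisopropylsilyloxy)phenyl]-6-(triisopropylsilyloxy)-1-benzofuran | ClCc1c(O[Si](C(C)C)(C(C)C)C(C)C)cc(O[Si](C(C)C)(C(C)C)C(C)C)cc1-c1cc2ccc(O[Si](C(C)C)(C(C)C)C(C)C)cc2o1
A7 | alternative 3 | tert-butyldimethylsilyl ether of 21 at the C6' oxygen | C=C(C)[C@H](O[Si](C)(C)C(C)(C)C)CC/C(C)=C/Cc1c(O[Si](C(C)C)(C(C)C)C(C)C)cc(O[Si](C(C)C)(C(C)C)C(C)C)cc1-c1cc2ccc(O[Si](C(C)C)(C(C)C)C(C)C)cc2o1
A8 | alternative 3 | {2-[(2-[(2E,6R)-6-(tert-butyldimethylsilyloxy)-3,7-dimethylocta-2,7-dien-1-yl]-3,5-bis(triisopropylsilyloxy)benzoyl)oxy]-4-(triisopropylsilyloxy)benzyl}triphenylphosphonium bromide | C=C(C)[C@H](O[Si](C)(C)C(C)(C)C)CC/C(C)=C/Cc1c(O[Si](C(C)C)(C(C)C)C(C)C)cc(O[Si](C(C)C)(C(C)C)C(C)C)cc1C(=O)Oc1cc(O[Si](C(C)C)(C(C)C)C(C)C)ccc1C[P+](c1ccccc1)(c1ccccc1)c1ccccc1.[Br-]
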